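**Strategy.** With the side chain numbered C1' (OCH2) to C8' (=CH2), the route cuts C1'–C2' and C3'–CH3. The methyl-branched E olefin C2'=C3' is read as a terminal alkyne, and the C7–O–C1'H2 ether as an aryloxymethyl cation on the intact coumarin (benzene ring fused to the pyranone ring). One operation, zirconium-catalysed methylalumination followed by capture with the chloromethyl ether, makes both bonds and fixes the E geometry; no ring or stereocentre is formed. The alkyne partner is the bis-silylated (3S,4S)-enyne 10, whose threo diol (C5', C6') comes unchanged from L-threonate, a chiral-pool C4 unit with the (R,R)-tartrate array and differentiated ends.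

Key step: step 10

Assumption: methyl 3,4-O-isopropylidene-L-threonate (1) is taken as a catalogue compound of the ascorbic acid chiral pool; its C2 and C3 become C6' and C5' of the target with no bond to either stereocentre ever broken.

**Step 1**
Reactants: 1 methyl 3,4-O-isopropylidene-L-threonate
Product: 2 methyl (2R)-2-[(tert-butyldimethylsilyl)oxy]-2-[(4S)-2,2-dimethyl-1,3-dioxolan-4-yl]acetate
Conditions: TBSCl, imidazole, DMF, rt
Reagents that add atoms: tert-butyldimethylsilyl chloride, CC(C)(C)[Si](C)(C)Cl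
Why: Imidazole-promoted silyl ether formation at the only free hydroxyl puts on the future C6' oxygen the group it keeps until the last step, and no stereocentre is touched.

**Step 2**
Reactants: 2 methyl (2R)-2-[(tert-butyldimethylsilyl)oxy]-2-[(4S)-2,2-dimethyl-1,3-dioxolan-4-yl]acetate
Product: 4 (1R)-1-[(tert-butyldimethylsilyl)oxy]-1-[(4S)-2,2-dimethyl-1,3-dioxolan-4-yl]propan-2-one, via Weinreb amide 3 (not isolated)
Conditions: MeNHOMe·HCl, iPrMgCl, THF, −20 °C; then MeMgBr, −20→0 °C
Reagents that add atoms: methylmagnesium bromide, C[Mg]Br; N,O-dimethylhydroxylamine hydrochloride, CNOC.Cl (its atoms stay only in intermediate 3)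
Why: Weinreb ketone synthesis in one flask, in which the chloromagnesium amide turns the ester into the N-methoxy-N-methylamide and the chelated tetrahedral adduct with MeMgBr collapses to the methyl ketone only on work-up, so over-addition is excluded and the α-stereocentre is not enolised.

**Step 3**
Reactants: 4 (1R)-1-[(tert-butyldimethylsilyl)oxy]-1-[(4S)-2,2-dimethyl-1,3-dioxolan-4-yl]propan-2-one
Product: 5 (4S)-4-[(1S)-1-[(tert-butyldimethylsilyl)oxy]-2-methylprop-2-en-1-yl]-2,2-dimethyl-1,3-dioxolane
Conditions: Ph3PCH3Br, KOtBu, THF, 0 °C; then 4, −78 °C→rt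
Reagents that add atoms: methyltriphenylphosphonium bromide, C[P+](c1ccccc1)(c1ccccc1)c1ccccc1.[Br-]
Why: Wittig methylenation of the methyl ketone builds the C7'=C8' isopropenyl group, and carbonyl addition at low temperature should outrun deprotonation at the hindered silyloxy-bearing carbon, so C6' keeps its configuration (the descriptor changes from R to S only through priorities).

**Step 4**
Reactants: 5 (4S)-4-[(1S)-1-[(tert-butyldimethylsilyl)oxy]-2-methylprop-2-en-1-yl]-2,2-dimethyl-1,3-dioxolane
Product: 6 (2S,3S)-3-[(tert-butyldimethylsilyl)oxy]-4-methylpent-4-ene-1,2-diol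
Conditions: AcOH/H2O (4:1), rt
Reagents that add atoms: none
Why: Acid-catalysed acetal hydrolysis, in which the terminal isopropylidene acetal should cleave much faster than the hindered secondary silyl ether, with neither the stereocentres nor the 1,1-disubstituted alkene engaged.

**Step 5**
Reactants: 6 (2S,3S)-3-[(tert-butyldimethylsilyl)oxy]-4-methylpent-4-ene-1,2-diol
Product: 8 (2S)-2-[(1S)-1-[(tert-butyldimethylsilyl)oxy]-2-methylprop-2-en-1-yl]oxirane, via primary monotosylate 7 (not isolated)
Conditions: TsCl, Et3N, Bu2SnO (cat.), CH2Cl2, 0 °C→rt; then K2CO3, MeOH, 0 °C→rt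
Reagents that add atoms: p-toluenesulfonyl chloride, Cc1ccc(cc1)S(Cl)(=O)=O (its atoms stay only in intermediate 7)
Why: Stannylene-acetal-directed sulfonylation places the tosyl group on the primary hydroxyl only, and carbonate then drives the 3-exo-tet intramolecular Williamson closure through the C5' alkoxide, so the C5'–O bond and its configuration are kept.

**Step 6**
Reactants: 8 (2S)-2-[(1S)-1-[(tert-butyldimethylsilyl)oxy]-2-methylprop-2-en-1-yl]oxirane
Product: 9 (3S,4S)-3-[(tert-butyldimethylsilyl)oxy]-2-methylhept-1-en-6-yn-4-ol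
Conditions: LiC≡CH·H2NCH2CH2NH2, DMSO, rt; H2O work-up
Reagents that add atoms: lithium acetylide–ethylenediamine complex, [Li]C#C.NCCN
Why: SN2 opening of the terminal epoxide at the unhindered C4' methylene by acetylide leaves the C5'–O bond and its configuration intact; a silyl shift between the two secondary oxygens under these basic conditions would be harmless because step 7 silylates both.

**Step 7**
Reactants: 9 (3S,4S)-3-[(tert-butyldimethylsilyl)oxy]-2-methylhept-1-en-6-yn-4-ol
Product: 10 (3S,4S)-3,4-bis[(tert-butyldimethylsilyl)oxy]-2-methylhept-1-en-6-yne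
Conditions: TBSOTf, 2,6-lutidine, CH2Cl2, −78→0 °C
Reagents that add atoms: tert-butyldimethylsilyl trifluoromethanesulfonate, CC(C)(C)[Si](C)(C)OS(=O)(=O)C(F)(F)F
Why: Silylation with the silyl triflate and a hindered pyridine base covers the crowded secondary hydroxyl next to the existing silyl ether without touching the terminal alkyne C–H or either stereocentre.

**Step 8**
Reactants: 11 7-hydroxy-8-methoxycoumarin
Product: 12 8-methoxy-7-[(methylsulfanyl)methoxy]-2H-chromen-2-one
Conditions: NaH, DMF, 0 °C; ClCH2SMe, NaI (cat.), 0 °C→rt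
Reagents that add atoms: chloromethyl methyl sulfide, CSCCl
Why: Williamson O-alkylation of the sodium phenoxide by the iodide-activated chloromethyl sulfide gives the O,S-acetal, and the lactone is not attacked by the hydride base at this temperature.

**Step 9**
Reactants: 12 8-methoxy-7-[(methylsulfanyl)methoxy]-2H-chromen-2-one
Product: 13 7-(chloromethoxy)-8-methoxy-2H-chromen-2-one
Conditions: SO2Cl2, CH2Cl2, −78→0 °C; volatiles evaporated, crude 13 used at once
Reagents that add atoms: sulfuryl chloride, O=S(=O)(Cl)Cl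
Why: Chlorinolysis of the O,S-acetal, in which S-chlorination and fragmentation of the chlorosulfonium ion give the aryl chloromethyl ether and volatile MeSCl, and the sulfide should react far faster than the lactone-deactivated arene.

**Step 10**
Reactants: 10 (3S,4S)-3,4-bis[(tert-butyldimethylsilyl)oxy]-2-methylhept-1-en-6-yne; 13 7-(chloromethoxy)-8-methoxy-2H-chromen-2-one
Product: 15 7-{[(2E,5S,6S)-5,6-bis[(tert-butyldimethylsilyl)oxy]-3,7-dimethylocta-2,7-dien-1-yl]oxy}-8-methoxy-2H-chromen-2-one, via alkenylalane 14 (not isolated)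
Conditions: Me3Al (2.5 equiv), Cp2ZrCl2 (0.25 equiv), CH2Cl2, 0 °C→rt; excess Me3Al evaporated; then 13 (1.3 equiv), CH2Cl2–hexane, −78→0 °C; cold aq. KNaC4H4O6 (potassium sodium tartrate)
Reagents that add atoms: trimethylaluminium, C[Al](C)C
Why: Zirconium-catalysed carboalumination (Negishi methylalumination) with electrophilic trapping: a methylzirconocene species activated by Me3Al adds methyl and metal syn across C2'≡C3', methyl going to the substituted carbon C3', and exchange to aluminium gives (E)-alkenylalane 14 with C4' and Al trans. Once the excess Me3Al is pumped off, the Lewis-acidic alane pulls chloride from 13 and the C2'–Al bond attacks the aryloxymethyl oxocarbenium carbon with retention of olefin geometry, forming C1'–C2'. The closest known reaction is the one-flask methylalumination of terminal alkynes with capture of the alkenylalane by chloromethyl methyl ether to give (E)-3-methylallyl ethers; 13 is an aryl member of the same α-chloro ether class and should ionise less readily. No ring is closed and no stereocentre is created; C5' and C6' come unchanged from 1, and the only element set is the E geometry of C2'=C3', dictated by the concerted syn addition. The step needs methyl at C3' (secured by the polarity of the terminal alkyne), reaction at the alkyne and not at the alkene (Cp2ZrCl2/Me3Al does not carbometalate the hindered 1,1-disubstituted C7'=C8') and survival of the lactone and silyl ethers (neutral alkenylalanes do not acylate at or below 0 °C, and the homopropargylic silyl ether is a tolerated spectator). The cold tartrate quench removes Me2AlCl before it can ionise the new allyl aryl ether.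

**Step 11**
Reactants: 15 7-{[(2E,5S,6S)-5,6-bis[(tert-butyldimethylsilyl)oxy]-3,7-dimethylocta-2,7-dien-1-yl]oxy}-8-methoxy-2H-chromen-2-one
Product: 16 7-{[(2E,5S,6S)-5,6-dihydroxy-3,7-dimethylocta-2,7-dien-1-yl]oxy}-8-methoxy-2H-chromen-2-one
Conditions: Bu4NF, AcOH, THF, 0 °C→rt
Reagents that add atoms: none
Why: Fluoride-induced desilylation of both secondary silyl ethers, buffered with acetic acid so that the coumarin lactone and the allyl aryl ether should stay intact, with C5' and C6' unaffected.

**Compound list**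

1 | methyl 3,4-O-isopropylidene-L-threonate, methyl (2R)-2-[(4S)-2,2-dimethyl-1,3-dioxolan-4-yl]-2-hydroxyacetate | COC(=O)[C@H](O)[C@@H]1COC(C)(C)O1 | starting material
2 | methyl (2R)-2-[(tert-butyldimethylsilyl)oxy]-2-[(4S)-2,2-dimethyl-1,3-dioxolan-4-yl]acetate | COC(=O)[C@H](O[Si](C)(C)C(C)(C)C)[C@@H]1COC(C)(C)O1 | intermediate
3 | (2R)-2-[(tert-butyldimethylsilyl)oxy]-2-[(4S)-2,2-dimethyl-1,3-dioxolan-4-yl]-N-methoxy-N-methylacetamide (Weinreb amide, not isolated) | CON(C)C(=O)[C@H](O[Si](C)(C)C(C)(C)C)[C@@H]1COC(C)(C)O1 | intermediate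
4 | (1R)-1-[(tert-butyldimethylsilyl)oxy]-1-[(4S)-2,2-dimethyl-1,3-dioxolan-4-yl]propan-2-one | CC(=O)[C@H](O[Si](C)(C)C(C)(C)C)[C@@H]1COC(C)(C)O1 | intermediate
5 | (4S)-4-[(1S)-1-[(tert-butyldimethylsilyl)oxy]-2-methylprop-2-en-1-yl]-2,2-dimethyl-1,3-dioxolane | C=C(C)[C@H](O[Si](C)(C)C(C)(C)C)[C@@H]1COC(C)(C)O1 | intermediate
6 | (2S,3S)-3-[(tert-butyldimethylsilyl)oxy]-4-methylpent-4-ene-1,2-diol | C=C(C)[C@H](O[Si](C)(C)C(C)(C)C)[C@@H](O)CO | intermediate
7 | (2S,3S)-3-[(tert-butyldimethylsilyl)oxy]-2-hydroxy-4-methylpent-4-en-1-yl 4-methylbenzenesulfonate (not isolated) | C=C(C)[C@H](O[Si](C)(C)C(C)(C)C)[C@@H](O)COS(=O)(=O)c1ccc(C)cc1 | intermediate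
8 | (2S)-2-[(1S)-1-[(tert-butyldimethylsilyl)oxy]-2-methylprop-2-en-1-yl]oxirane | C=C(C)[C@H](O[Si](C)(C)C(C)(C)C)[C@@H]1CO1 | intermediate
9 | (3S,4S)-3-[(tert-butyldimethylsilyl)oxy]-2-methylhept-1-en-6-yn-4-ol | C=C(C)[C@H](O[Si](C)(C)C(C)(C)C)[C@@H](O)CC#C | intermediate
10 | (3S,4S)-3,4-bis[(tert-butyldimethylsilyl)oxy]-2-methylhept-1-en-6-yne | C=C(C)[C@H](O[Si](C)(C)C(C)(C)C)[C@@H](O[Si](C)(C)C(C)(C)C)CC#C | intermediate
11 | 7-hydroxy-8-methoxycoumarin (7-hydroxy-8-methoxy-2H-chromen-2-one) | Oc1ccc2ccc(=O)oc2c1OC | starting material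
12 | 8-methoxy-7-[(methylsulfanyl)methoxy]-2H-chromen-2-one | CSCOc1ccc2ccc(=O)oc2c1OC | intermediate
13 | 7-(chloromethoxy)-8-methoxy-2H-chromen-2-one | ClCOc1ccc2ccc(=O)oc2c1OC | intermediate
14 | dimethyl[(1E,4S,5S)-4,5-bis[(tert-butyldimethylsilyl)oxy]-2,6-dimethylhepta-1,6-dien-1-yl]alumane (not isolated) | C=C(C)[C@H](O[Si](C)(C)C(C)(C)C)[C@@H](O[Si](C)(C)C(C)(C)C)C/C(C)=C/[Al](C)C | intermediate
15 | 7-{[(2E,5S,6S)-5,6-bis[(tert-butyldimethylsilyl)oxy]-3,7-dimethylocta-2,7-dien-1-yl]oxy}-8-methoxy-2H-chromen-2-one | C=C(C)[C@H](O[Si](C)(C)C(C)(C)C)[C@@H](O[Si](C)(C)C(C)(C)C)C/C(C)=C/COc1ccc2ccc(=O)oc2c1OC | intermediate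
16 | 7-{[(2E,5S,6S)-5,6-dihydroxy-3,7-dimethylocta-2,7-dien-1-yl]oxy}-8-methoxy-2H-chromen-2-one | C=C(C)[C@H](O)[C@@H](O)C/C(C)=C/COc1ccc2ccc(=O)oc2c1OC | target

**Step count and risks**

Total step count: 11. Longest linear sequence: 9 steps (steps 1–7, 10, 11, from 1); the branch from 11 has two steps (8, 9).

Steps most likely to fail:

1. Step 10. The alkenylalane may ionise the aryl chloromethyl ether too slowly, so that methyl transfer from aluminium or hydrolysis of the labile 13 competes, or Me2AlCl may ionise the freshly formed allyl aryl ether. The fallback sets out from enyne 10: the same methylalumination gives 14, and n-BuLi converts it into lithium butyl[(1E,4S,5S)-4,5-bis[(tert-butyldimethylsilyl)oxy]-2,6-dimethylhepta-1,6-dien-1-yl]dimethylaluminate F1. Paraformaldehyde then gives the allylic alcohol (2E,5S,6S)-5,6-bis[(tert-butyldimethylsilyl)oxy]-3,7-dimethylocta-2,7-dien-1-ol F2, and Mitsunobu etherification of F2 with phenol 11 (PPh3, DIAD, THF) comes back to the route at 15. Compound 13 is then no longer needed.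

2. Step 3. The basic ylide may deprotonate ketone 4 at the silyloxy-bearing carbon, leading to epimerisation at C6' or β-elimination of the dioxolane oxygen. The fallback sets out from ester 2: excess MeMgBr gives the tertiary alcohol (1R)-1-[(tert-butyldimethylsilyl)oxy]-1-[(4S)-2,2-dimethyl-1,3-dioxolan-4-yl]-2-methylpropan-2-ol F3, and dehydration with the Burgess reagent towards a methyl group comes back to the route at 5.

3. Step 6. Under the strongly basic conditions in DMSO, silyl transfer, partial silyl loss or slow opening beside the bulky silyloxy group may erode the material balance. The fallback sets out from diol 6 and avoids any free alkoxide. Tf2O with 2,6-lutidine at −78 °C gives the primary triflate (2S,3S)-3-[(tert-butyldimethylsilyl)oxy]-2-hydroxy-4-methylpent-4-en-1-yl trifluoromethanesulfonate F4. TBSOTf added to the same flask silylates it to (2S,3S)-2,3-bis[(tert-butyldimethylsilyl)oxy]-4-methylpent-4-en-1-yl trifluoromethanesulfonate F5. LiC≡CSiMe3 in THF–DMPU at −78 °C displaces the triflate to give [(4S,5S)-4,5-bis[(tert-butyldimethylsilyl)oxy]-6-methylhept-6-en-1-yn-1-yl]trimethylsilane F6, and K2CO3 in MeOH removes the C-silyl group to come back to the route at 10.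

**Further compounds**

F1 | step 10 | lithium butyl[(1E,4S,5S)-4,5-bis[(tert-butyldimethylsilyl)oxy]-2,6-dimethylhepta-1,6-dien-1-yl]dimethylaluminate | C=C(C)[C@H](O[Si](C)(C)C(C)(C)C)[C@@H](O[Si](C)(C)C(C)(C)C)C/C(C)=C/[Al-](C)(C)CCCC.[Li+]
F2 | step 10 | (2E,5S,6S)-5,6-bis[(tert-butyldimethylsilyl)oxy]-3,7-dimethylocta-2,7-dien-1-ol | C=C(C)[C@H](O[Si](C)(C)C(C)(C)C)[C@@H](O[Si](C)(C)C(C)(C)C)C/C(C)=C/CO
F3 | step 3 | (1R)-1-[(tert-butyldimethylsilyl)oxy]-1-[(4S)-2,2-dimethyl-1,3-dioxolan-4-yl]-2-methylpropan-2-ol | CC(C)(O)[C@H](O[Si](C)(C)C(C)(C)C)[C@@H]1COC(C)(C)O1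
F4 | step 6 | (2S,3S)-3-[(tert-butyldimethylsilyl)oxy]-2-hydroxy-4-methylpent-4-en-1-yl trifluoromethanesulfonate | C=C(C)[C@H](O[Si](C)(C)C(C)(C)C)[C@@H](O)COS(=O)(=O)C(F)(F)F
F5 | step 6 | (2S,3S)-2,3-bis[(tert-butyldimethylsilyl)oxy]-4-methylpent-4-en-1-yl trifluoromethanesulfonate | C=C(C)[C@H](O[Si](C)(C)C(C)(C)C)[C@@H](O[Si](C)(C)C(C)(C)C)COS(=O)(=O)C(F)(F)F
F6 | step 6 | [(4S,5S)-4,5-bis[(tert-butyldimethylsilyl)oxy]-6-methylhept-6-en-1-yn-1-yl]trimethylsilane | C=C(C)[C@H](O[Si](C)(C)C(C)(C)C)[C@@H](O[Si](C)(C)C(C)(C)C)CC#C[Si](C)(C)C
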